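Ring numbering: C1 (CClCH3), C2 (CH2), C3 (CBrCH3), C4 (CH–chlorovinyl), C5 (CH2), C6 (CHBr). The cyclohexane is cut at C5–C6 and C3–C4. The key step exploits that C6–C1(CH3)–C2–C3(CH3) is a masked 1,3-dimethylbutadiene and C4–C5 an acrolein unit. One amine-catalysed enantioselective Diels–Alder reaction of two commercial, acyclic, achiral partners, (E)-2-methylpenta-1,3-diene and acrolein, closes the ring, fixes C4 absolutely and sets the C3 methyl cis to the side chain. The surviving C1=C2 alkene holds the chlorine-bearing C1 and is allylic to both bromine-bearing carbons, so the three ring halogens follow by substrate-controlled relay from the C3/C4 pair.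

Key step: step 1

Convention: α is the ring face that carries the C4 side chain and β is the opposite face; the ring numbering above is kept for all intermediates.
Assumption: the (5S)-catalyst is taken to expose the iminium face that leads to (1R,2S)-3, as the usual shielding model predicts; if the sense were opposite, the (5R)-catalyst would be used without other change.

Step 1
Reactants: 1 (E)-2-methylpenta-1,3-diene; 2 acrolein
Product: 3 (1R,2S)-2,4-dimethylcyclohex-3-ene-1-carbaldehyde
Conditions: (5S)-5-benzyl-2,2,3-trimethylimidazolidin-4-one·HCl (20 mol %), CH3NO2/H2O 95:5, 0 °C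
Reagents that add atoms: none
Why: Reversible condensation of 2 with the chiral secondary ammonium salt gives an E-configured unsaturated iminium ion whose lowered LUMO reacts with the s-cis conformer of 1 in a concerted but asynchronous [4+2] cycloaddition, and hydrolysis then releases 3 and the amine; the closest known reaction type is the iminium-catalysed enantioselective Diels–Alder reaction of enals with acyclic dienes. The only ring formed, the six-membered carbocycle C1–C6, is closed in a suprafacial-suprafacial [4π+2π] mode by making C5–C6 (the more advanced bond) and C3–C4 in the same event. C4 is controlled by the catalyst, whose benzyl group covers one face of the iminium π system so that the diene adds to the open face. C3 is controlled by the E geometry of the C2=C3 bond of 1 together with the endo orientation of the iminium group, which places the C3 methyl cis to the formyl group (both α). The step needs regioselectivity, secured because both methyl groups of 1 raise the HOMO coefficient at its CH2 terminus (C6), which pairs with the β-carbon of the iminium ion (C5). It also needs diene-geometry selectivity, secured because any Z isomer of 1 cannot reach the s-cis conformation and is left unchanged.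

Step 2
Reactants: 3 (1R,2S)-2,4-dimethylcyclohex-3-ene-1-carbaldehyde
Product: 4 (3R,4R)-4-[(E)-2-chloroethenyl]-1,3-dimethylcyclohex-1-ene
Conditions: CrCl2, CHCl3, THF, 65 °C
Reagents that add atoms: chloroform, ClC(Cl)Cl
Why: In this Takai–Utimoto chloro-olefination the geminal dichromium reagent from CHCl3 adds to the aldehyde and eliminates to the E-alkenyl chloride under non-basic conditions, so the epimerisable C4 centre and the ring alkene should stay untouched, and it is run before any reducible C–Br bond is present.

Step 3
Reactants: 4 (3R,4R)-4-[(E)-2-chloroethenyl]-1,3-dimethylcyclohex-1-ene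
Product: 5 (1R,4R,5R)-5-[(E)-2-chloroethenyl]-2,4-dimethylcyclohex-2-en-1-ol
Conditions: SeO2 (cat.), t-BuOOH, CH2Cl2, 0 to 23 °C
Reagents that add atoms: tert-butyl hydroperoxide, CC(C)(C)OO (net oxygen source, relayed through SeO2, O=[Se]=O)
Why: Selenium dioxide allylic hydroxylation (ene reaction then [2,3]-sigmatropic shift) attacks the ring CH2 at the more substituted alkene terminus (C6), and both suprafacial events should run on the β face opposite the C3 methyl and C4 side chain, removing the pseudoaxial C6–Hβ and delivering a β hydroxyl group, while the electron-poor chloroalkene is inert.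

Step 4
Reactants: 5 (1R,4R,5R)-5-[(E)-2-chloroethenyl]-2,4-dimethylcyclohex-2-en-1-ol
Product: 6 (3R,4R,6S)-6-bromo-4-[(E)-2-chloroethenyl]-1,3-dimethylcyclohex-1-ene
Conditions: CBr4, PPh3, CH2Cl2, −40 to 0 °C, crude product used at once
Reagents that add atoms: carbon tetrabromide, BrC(Br)(Br)Br
Why: In the Appel reaction bromide displaces the pseudoaxial β oxyphosphonium group by SN2 with inversion while C1 is still sp2 and unhindered, which sets C6–Br α (cis to the side chain), and SN2′ attack at C2 is discouraged by the neighbouring branched C3.

Step 5
Reactants: 6 (3R,4R,6S)-6-bromo-4-[(E)-2-chloroethenyl]-1,3-dimethylcyclohex-1-ene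
Product: 9 (3R,4S,6S)-4-bromo-3-chloro-6-[(E)-2-chloroethenyl]-1,3-dimethylcyclohex-1-ene, via β-chloro selenide 7 (not isolated), via selenoxide 8 (not isolated)
Conditions: PhSeCl, CH2Cl2, −78 to 23 °C; then mCPBA, −78 °C; then Et3N, −78 to 23 °C
Reagents that add atoms: benzeneselenenyl chloride, Cl[Se]c1ccccc1 (Cl stays, PhSe only in 7 and 8); mCPBA, OOC(=O)c1cccc(Cl)c1 (O only in 8)
Why: Anti chloroselenenylation followed by selenoxide syn elimination is the known route from alkenes to transposed allylic chlorides, in which the reversibly formed seleniranium ion on the open β face is opened trans-diaxially and in the Markovnikov sense by chloride at C1 from the α face (setting C1 with Cl cis to C6–Br without a free cation that bromine could bridge), and the C2 selenoxide can eliminate only towards the cis C3–Hβ because C1 bears no hydrogen.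

Step 6
Reactants: 9 (3R,4S,6S)-4-bromo-3-chloro-6-[(E)-2-chloroethenyl]-1,3-dimethylcyclohex-1-ene
Product: 10 (1R,2S,4S,5R)-1,4-dibromo-5-chloro-2-[(E)-2-chloroethenyl]-1,5-dimethylcyclohexane
Conditions: Co(acac)2 (cat.), t-BuOOH (cat.), Et3SiH, TsBr, CH2Cl2/i-PrOH, 0 to 23 °C
Reagents that add atoms: 4-toluenesulfonyl bromide, Cc1ccc(cc1)S(=O)(=O)Br
Why: In this cobalt-hydride hydrogen-atom-transfer Markovnikov hydrobromination the hydrogen atom adds to C2 of the trisubstituted alkene (the 1,2-disubstituted chloroalkene is much slower and no halogen sits β to the radical), and the planar tertiary C3 radical should take bromine from TsBr on the β face because the axial C1–Cl blocks the α face, giving equatorial Br and axial methyl at C3.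

Compound list
1 | (E)-2-methylpenta-1,3-diene | C=C(C)/C=C/C | starting material
2 | acrolein (prop-2-enal) | C=CC=O | starting material
3 | (1R,2S)-2,4-dimethylcyclohex-3-ene-1-carbaldehyde (formyl and C3 methyl cis) | CC1=C[C@H](C)[C@H](C=O)CC1 | intermediate
4 | (3R,4R)-4-[(E)-2-chloroethenyl]-1,3-dimethylcyclohex-1-ene | CC1=C[C@H](C)[C@H](/C=C/Cl)CC1 | intermediate
5 | (1R,4R,5R)-5-[(E)-2-chloroethenyl]-2,4-dimethylcyclohex-2-en-1-ol (C6–OH β) | CC1=C[C@H](C)[C@H](/C=C/Cl)C[C@H]1O | intermediate
6 | (3R,4R,6S)-6-bromo-4-[(E)-2-chloroethenyl]-1,3-dimethylcyclohex-1-ene (C6–Br α) | CC1=C[C@H](C)[C@H](/C=C/Cl)C[C@@H]1Br | intermediate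
7 | β-chloro selenide, PhSeCl adduct of 6 (C1–Cl α, C2–SePh β) | C[C@@]1(Cl)[C@@H]([Se]c2ccccc2)[C@H](C)[C@H](/C=C/Cl)C[C@@H]1Br | intermediate
8 | selenoxide of 7 | C[C@@]1(Cl)[C@@H]([Se](=O)c2ccccc2)[C@H](C)[C@H](/C=C/Cl)C[C@@H]1Br | intermediate
9 | (3R,4S,6S)-4-bromo-3-chloro-6-[(E)-2-chloroethenyl]-1,3-dimethylcyclohex-1-ene | C[C@@]1(Cl)C=C(C)[C@H](/C=C/Cl)C[C@@H]1Br | intermediate
10 | (1R,2S,4S,5R)-1,4-dibromo-5-chloro-2-[(E)-2-chloroethenyl]-1,5-dimethylcyclohexane | C[C@@]1(Cl)C[C@@](C)(Br)[C@H](/C=C/Cl)C[C@@H]1Br | target

Total step count: 6. Longest linear sequence: 6.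

Steps most likely to fail

**Step 5.**
- What may go wrong: the reversible PhSeCl addition may not proceed far enough on the hindered, bromine-deactivated alkene. Chloride may open the seleniranium ion at C2. The tertiary allylic chloride may undergo allylic shift during the oxidative stage.
- Fallback (sets out from 6, comes back at 9): peracid epoxidation of 6 on the open β face should give the β-epoxide F1. Anhydrous HCl in Et2O at low temperature should open it trans-diaxially at the tertiary C1 with inversion to the chlorohydrin F2 (C1–Cl α, C2–OH β). Burgess dehydration (methyl N-(triethylammoniosulfonyl)carbamate, benzene, 50 °C) is a syn elimination that can only use the cis C3–Hβ, so it should return 9.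

**Step 4.**
- What may go wrong: ionisation or bromide exchange at the allylic C6 may erode the inversion, and attack at C2 would give the transposed bromide.
- Fallback (sets out from 5, comes back at 6): bromine is brought in by two stereodefined allylic transpositions instead of a direct displacement. PhNCO should convert 5 into the N-phenylcarbamate F3. Deprotonation (n-BuLi), CuI·2PPh3 and PhMe2SiLi should deliver silicon intramolecularly to C2, syn to the leaving group (syn SN2′). This should give the allylsilane F4 (C2–SiMe2Ph β, C1=C6 alkene). Bromodesilylation with NBS at −78 °C is an anti SE2′ process free of bromide ion. It should place bromine on the α face of C6 and restore the C1=C2 alkene of 6.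

**Step 6.**
- What may go wrong: hydrogen-atom transfer to the hindered C2 may be slow. Tosyl radicals may start a chain bromosulfonylation. Bromine transfer to the planar C3 radical may show poor facial selectivity.
- Fallback (sets out from 9, comes back at 10): Mukaiyama hydration (Mn(dpm)3, PhSiH3, O2, CH2Cl2/i-PrOH) should give the tertiary alcohol F5. Me3SiBr in CH2Cl2 at −20 °C should then replace the hydroxyl group through the C3 cation. Both C3 epimers of the alcohol converge on that cation. Bromide should capture it from the β face because the axial C1–Cl blocks the α face. The C1–Cl bond itself is deactivated towards ionisation by the vicinal C6–Br.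

Further compounds
F1 | step 5 | β-epoxide of 6, 5-bromo-3-[(E)-2-chloroethenyl]-2,6-dimethyl-7-oxabicyclo[4.1.0]heptane | C[C@]12O[C@H]1[C@H](C)[C@H](/C=C/Cl)C[C@@H]2Br
F2 | step 5 | chlorohydrin, 3-bromo-2-chloro-5-[(E)-2-chloroethenyl]-2,6-dimethylcyclohexan-1-ol (C1–Cl α, C2–OH β) | C[C@@]1(Cl)[C@@H](O)[C@H](C)[C@H](/C=C/Cl)C[C@@H]1Br
F3 | step 4 | N-phenylcarbamate of 5 | CC1=C[C@H](C)[C@H](/C=C/Cl)C[C@H]1OC(=O)Nc2ccccc2
F4 | step 4 | allylsilane (C2–SiMe2Ph β, C1=C6 alkene) | CC1=CC[C@@H](/C=C/Cl)[C@@H](C)[C@@H]1[Si](C)(C)c2ccccc2
F5 | step 6 | tertiary alcohol, 4-bromo-5-chloro-2-[(E)-2-chloroethenyl]-1,5-dimethylcyclohexan-1-ol (C3–OH β drawn) | C[C@@]1(Cl)C[C@@](C)(O)[C@H](/C=C/Cl)C[C@@H]1Br
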